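**Retrosynthetic overview**

1. Feature (numbering in the remark below): the C11–C12 bond of the central cyclobutane joins the two CHBr carbons and lies opposite the C5–C6 bond between the two spiro carbons with their trans lactone oxygens. It is made last among the cyclobutane bonds, as a C=C bond, from a thiolane whose C3/C4 are the future C5/C6 with both oxygens and both carboxyl carbons in place.
2. Target ⇒ (R)-carbinol (acetylation) ⇒ C9 ketone (CBS reduction) ⇒ bis(tetronic acid) (two vinyl bromides with oxalyl bromide) ⇒ O-hexanoyl/O-(3-oxohexanoyl) diester of a dibromo trans-diol (two Lacey–Dieckmann closures).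
3. Dibromo diol ⇒ trans-bis(silyloxy)cyclobutene (anti-dibromination, desilylation) ⇒ α-chlorothiolane 1,1-dioxide (Ramberg–Bäcklund contraction with loss of SO2).
4. Thiolane ⇒ parent thiocarbonyl ylide + dimethyl (E)-bis(benzoyloxy)fumarate ([3+2]), resolved on a chiral phase; benzoates exchanged for silyl ethers.
5. Ring order: thiolane (step 2) → cyclobutane by ring contraction (step 7) → butenolide rings A and B (step 13).

Key step: step 7

Remark on the chemistry (assumptions): the target is numbered as a 1,7-dioxadispiro[4.0.4.2]dodecane. Ring A is O1–C5 (butyl on C3, Br on C4), ring B is C6–C10 (acetoxybutyl on C9, Br on C10), C11 is next to C6 and C12 next to C5. The absolute configuration of resolved thiolane 6 is assumed to be secured by anomalous-dispersion X-ray analysis (sulfur).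

**Route**

Step 1
Reactants: 1 dimethyl dihydroxyfumarate
Product: 2 dimethyl (E)-2,3-bis(benzoyloxy)but-2-enedioate
Conditions: BzCl (2.4 equiv), pyridine, CH2Cl2, 0 °C → rt
Reagents that add atoms: benzoyl chloride, O=C(Cl)c1ccccc1
Why: Pyridine-mediated O-acylation of the acidic enediol hydroxyls (Einhorn-type acylation) should cap both oxygens faster than the enediol can tautomerise, so the E geometry is kept and an electron-poor enol ester alkene results.

Step 2
Reactants: 2 dimethyl (E)-2,3-bis(benzoyloxy)but-2-enedioate; 3 chloromethyl (trimethylsilyl)methyl sulfide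
Product: 5 racemic dimethyl trans-3,4-bis(benzoyloxy)thiolane-3,4-dicarboxylate, via thiocarbonyl ylide 4 (not isolated)
Conditions: CsF, MeCN, rt, slow addition of 3 (2.5 equiv)
Reagents that add atoms: none
Why: Fluoride removes the silyl group of 3 and chloride leaves in a 1,3-elimination to give ylide 4, whose suprafacial 1,3-dipolar cycloaddition to the doubly ester-activated alkene transfers the E geometry into the trans relationship of the two benzoyloxy groups; with no chiral element both enantiomers form equally.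

Step 3
Reactants: 5 racemic dimethyl trans-3,4-bis(benzoyloxy)thiolane-3,4-dicarboxylate
Product: 6 dimethyl (3R,4R)-3,4-bis(benzoyloxy)thiolane-3,4-dicarboxylate
Conditions: preparative SFC, amylose tris(3,5-dimethylphenylcarbamate) stationary phase, CO2/MeOH
Reagents that add atoms: none
Why: Chromatographic resolution on a chiral stationary phase (no bond is made or broken) should separate the enantiomers of the UV-active dibenzoate, and the (3R,4R) isomer is carried on.

Step 4
Reactants: 6 dimethyl (3R,4R)-3,4-bis(benzoyloxy)thiolane-3,4-dicarboxylate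
Product: 7 dimethyl (3R,4R)-3,4-dihydroxythiolane-3,4-dicarboxylate
Conditions: K2CO3 (0.3 equiv), MeOH, 0 °C
Reagents that add atoms: none
Why: Carbonate-catalysed transesterification (Zemplén-type methanolysis) removes the benzoates as methyl benzoate while exchange at the methyl esters is degenerate; the low temperature is chosen so that the tertiary alkoxide does not enter a retro-aldol/aldol equilibrium that would scramble C3 and C4, and enantiomeric purity is checked again on 8.

Step 5
Reactants: 7 dimethyl (3R,4R)-3,4-dihydroxythiolane-3,4-dicarboxylate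
Product: 8 dimethyl (3R,4R)-3,4-bis[(tert-butyldimethylsilyl)oxy]thiolane-3,4-dicarboxylate
Conditions: TBSOTf (3 equiv), 2,6-lutidine, CH2Cl2, 0 °C → rt
Reagents that add atoms: tert-butyldimethylsilyl triflate, CC(C)(C)[Si](C)(C)OS(=O)(=O)C(F)(F)F
Why: A silyl triflate with a hindered pyridine base silylates tertiary α-hydroxy esters (standard silyl ether formation), and the trans arrangement keeps the two large groups on opposite ring faces.

Step 6
Reactants: 8 dimethyl (3R,4R)-3,4-bis[(tert-butyldimethylsilyl)oxy]thiolane-3,4-dicarboxylate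
Product: 10 dimethyl (2R,3R,4R)-3,4-bis[(tert-butyldimethylsilyl)oxy]-2-chlorothiolane-3,4-dicarboxylate 1,1-dioxide, via α-chlorosulfide 9 (not isolated)
Conditions: NCS (1.05 equiv), CH2Cl2, 0 °C → rt; then mCPBA (2.5 equiv), NaHCO3, CH2Cl2, 0 °C → rt
Reagents that add atoms: N-chlorosuccinimide, O=C1CCC(=O)N1Cl; 3-chloroperbenzoic acid, OOC(=O)c1cccc(Cl)c1
Why: NCS chlorinates the sulfide by a Pummerer-type sequence (chlorosulfonium, thionium ion, chloride return) at one of the two α-carbons, which are equivalent by the C2 axis and have no β-hydrogen for elimination, and mCPBA then oxidises sulfur to the sulfone; chloride should add anti to the neighbouring silyloxy group, but the C2 epimer would serve equally in step 7.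

Step 7
Reactants: 10 dimethyl (2R,3R,4R)-3,4-bis[(tert-butyldimethylsilyl)oxy]-2-chlorothiolane-3,4-dicarboxylate 1,1-dioxide
Product: 12 dimethyl (1R,2R)-1,2-bis[(tert-butyldimethylsilyl)oxy]cyclobut-3-ene-1,2-dicarboxylate, via episulfone 11 (not isolated)
Conditions: KOtBu (2.5 equiv), THF, −78 → −30 °C; cold aqueous NH4Cl quench, solution kept cold
Reagents that add atoms: none
Why: tert-Butoxide removes a C5 proton (and reversibly the more acidic C2–H, which only epimerises the chloride), and the C5 carbanion displaces chloride from C2 across the ring in a 3-exo-tet closure to the cis-fused episulfone 11, which loses SO2 cheletropically; the closest known reaction type is the Ramberg–Bäcklund contraction of α-chlorothiolane 1,1-dioxides to cyclobutenes. The four-membered ring thus arises by extrusion from the bicyclic episulfone and not by a direct four-membered closure, the former S–CH carbons becoming the alkene carbons. No stereocentre is formed, and the quaternary C3 and C4 carry no acidic hydrogen, so the (R,R)-trans-bis(silyloxy) diester array passes unchanged into 12. The selectivity needed is 1,3-displacement over E1cB loss of a β-silyloxy group from either sulfonyl carbanion and over attack on the esters; it is secured by silanolate being a poor nucleofuge (as β-alkoxy groups survive such contractions), by the hindered base and by the low temperature. Because 12 is a donor-substituted cyclobutene prone to conrotatory ring opening, it is not stored but brominated at once.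

Step 8
Reactants: 12 dimethyl (1R,2R)-1,2-bis[(tert-butyldimethylsilyl)oxy]cyclobut-3-ene-1,2-dicarboxylate
Product: 13 dimethyl (1R,2R,3R,4R)-3,4-dibromo-1,2-bis[(tert-butyldimethylsilyl)oxy]cyclobutane-1,2-dicarboxylate
Conditions: Br2 (1.05 equiv), CH2Cl2, −78 → −40 °C, dark
Reagents that add atoms: bromine, BrBr
Why: Electrophilic anti addition through a bromonium ion whose two faces are equivalent by the C2 axis; bromide should open it at the carbon where it enters anti to the vicinal C–O bond and away from the neighbouring silyloxy group (polar and steric preference), placing each bromine trans to the adjacent silyloxy group and cis to the adjacent ester.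

Step 9
Reactants: 13 dimethyl (1R,2R,3R,4R)-3,4-dibromo-1,2-bis[(tert-butyldimethylsilyl)oxy]cyclobutane-1,2-dicarboxylate
Product: 14 dimethyl (1R,2R,3R,4R)-3,4-dibromo-1,2-dihydroxycyclobutane-1,2-dicarboxylate
Conditions: 48% aqueous HF, MeCN, 0 °C → rt
Reagents that add atoms: none
Why: Acidic fluoride cleaves the tertiary silyl ethers (desilylation) without forming an alkoxide, which matters because an alkoxide β to an ester on the strained ring could fragment by retro-aldol cleavage; the vicinal dibromide is inert to HF.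

Step 10
Reactants: 14 dimethyl (1R,2R,3R,4R)-3,4-dibromo-1,2-dihydroxycyclobutane-1,2-dicarboxylate; 15 hexanoyl chloride
Product: 16 dimethyl (1R,2R,3R,4R)-3,4-dibromo-1-(hexanoyloxy)-2-hydroxycyclobutane-1,2-dicarboxylate
Conditions: 15 (1.0 equiv, slow addition), pyridine, DMAP (0.1 equiv), CH2Cl2, −20 → 0 °C
Reagents that add atoms: none
Why: DMAP-catalysed esterification through the N-acylpyridinium ion under weakly basic conditions; the two hydroxyls are homotopic, so one equivalent of 15 should give mainly the monoester, with diester removed and unreacted 14 recycled.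

Step 11
Reactants: 17 Meldrum's acid; 18 butanoyl chloride
Product: 19 5-(1-hydroxybutylidene)-2,2-dimethyl-1,3-dioxane-4,6-dione
Conditions: pyridine (2 equiv), CH2Cl2, 0 °C → rt; dilute HCl wash
Reagents that add atoms: none
Why: C-Acylation of Meldrum's acid by an acid chloride in the presence of pyridine, the standard preparation of acyl Meldrum's acids.

Step 12
Reactants: 16 dimethyl (1R,2R,3R,4R)-3,4-dibromo-1-(hexanoyloxy)-2-hydroxycyclobutane-1,2-dicarboxylate; 19 5-(1-hydroxybutylidene)-2,2-dimethyl-1,3-dioxane-4,6-dione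
Product: 21 dimethyl (1R,2R,3R,4R)-3,4-dibromo-1-(hexanoyloxy)-2-[(3-oxohexanoyl)oxy]cyclobutane-1,2-dicarboxylate, via butanoylketene 20 (not isolated)
Conditions: 19 (2.5 equiv), toluene, 85 °C
Reagents that add atoms: none
Why: Thermal fragmentation of 19 releases acetone, CO2 and acylketene 20, which is trapped by the hindered tertiary hydroxyl under neutral conditions to give the β-keto ester (acylketene acylation), leaving the hexanoate and the dibromide untouched.

Step 13
Reactants: 21 dimethyl (1R,2R,3R,4R)-3,4-dibromo-1-(hexanoyloxy)-2-[(3-oxohexanoyl)oxy]cyclobutane-1,2-dicarboxylate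
Product: 23 (5S,6S,11R,12R)-11,12-dibromo-9-butanoyl-3-butyl-4,10-dihydroxy-1,7-dioxadispiro[4.0.4.2]dodeca-3,9-diene-2,8-dione, via ring-A tetronate 22 (not isolated)
Conditions: KN(SiMe3)2 (4 equiv), THF, −78 °C → rt; then 1 M HCl
Reagents that add atoms: none
Why: Two Dieckmann (Lacey–Dieckmann) closures in which first the hexanoate enolate and then the β-keto ester enolate attack their geminal methyl ester in a 5-exo-trig mode to give the spiro tetronic acids, the five-membered closure being preferred over attack on the ester of the neighbouring carbon; the non-nucleophilic amide base avoids deacylation, and no stereocentre is touched.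

Step 14
Reactants: 23 (5S,6S,11R,12R)-11,12-dibromo-9-butanoyl-3-butyl-4,10-dihydroxy-1,7-dioxadispiro[4.0.4.2]dodeca-3,9-diene-2,8-dione
Product: 24 (5S,6S,11R,12R)-4,10,11,12-tetrabromo-9-butanoyl-3-butyl-1,7-dioxadispiro[4.0.4.2]dodeca-3,9-diene-2,8-dione
Conditions: (COBr)2 (4 equiv), DMF (cat.), CH2Cl2, 0 °C → rt
Reagents that add atoms: oxalyl bromide, O=C(Br)C(Br)=O
Why: Vilsmeier-type activation of the vinylogous acids followed by addition–elimination of bromide converts both ring enols into vinyl bromides, the 3-acyltetronic acid being expected to react at its ring enol as cyclic 2-acyl-1,3-diones do on conversion into 3-halo-2-acylenones.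

Step 15
Reactants: 24 (5S,6S,11R,12R)-4,10,11,12-tetrabromo-9-butanoyl-3-butyl-1,7-dioxadispiro[4.0.4.2]dodeca-3,9-diene-2,8-dione
Product: 25 (5S,6S,11R,12R)-4,10,11,12-tetrabromo-3-butyl-9-[(1R)-1-hydroxybutyl]-1,7-dioxadispiro[4.0.4.2]dodeca-3,9-diene-2,8-dione
Conditions: (S)-Me-CBS oxazaborolidine (0.2 equiv), catecholborane (1.5 equiv), toluene, −78 °C
Reagents that add atoms: none
Why: Corey–Bakshi–Shibata reduction in which the ketone binds the (S)-oxazaborolidine with the large alkenyl (butenolide) residue away from the catalyst and hydride is delivered to the face that gives the (R)-carbinol, the remote ring stereocentres having little influence; lactones and C–Br bonds are inert to catecholborane at −78 °C.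

Step 16
Reactants: 25 (5S,6S,11R,12R)-4,10,11,12-tetrabromo-3-butyl-9-[(1R)-1-hydroxybutyl]-1,7-dioxadispiro[4.0.4.2]dodeca-3,9-diene-2,8-dione
Product: 26 (1R)-1-[(5S,6S,11R,12R)-4,10,11,12-tetrabromo-3-butyl-2,8-dioxo-1,7-dioxadispiro[4.0.4.2]dodeca-3,9-dien-9-yl]butyl acetate (CNP0268004.1)
Conditions: Ac2O (1.5 equiv), Sc(OTf)3 (2 mol %), MeCN, 0 °C
Reagents that add atoms: acetic anhydride, CC(=O)OC(C)=O
Why: Lewis-acid-catalysed acetylation of the secondary alcohol, chosen over pyridine/DMAP because nucleophilic amines can add to a 4-bromobutenolide, proceeds with retention at C1′ and gives the target.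

**Compound list**

1 | dimethyl dihydroxyfumarate | COC(=O)/C(O)=C(O)/C(=O)OC | starting material
2 | dimethyl (E)-2,3-bis(benzoyloxy)but-2-enedioate | COC(=O)/C(OC(=O)c1ccccc1)=C(OC(=O)c1ccccc1)/C(=O)OC | intermediate
3 | chloromethyl (trimethylsilyl)methyl sulfide | C[Si](C)(C)CSCCl | starting material
4 | thioformaldehyde S-methylide (parent thiocarbonyl ylide) | [CH2-][S+]=C | intermediate (not isolated)
5 | racemic dimethyl trans-3,4-bis(benzoyloxy)thiolane-3,4-dicarboxylate (1:1 mixture of the 3R,4R and 3S,4S enantiomers) | COC(=O)[C@@]1(OC(=O)c2ccccc2)CSC[C@]1(OC(=O)c2ccccc2)C(=O)OC.COC(=O)[C@]1(OC(=O)c2ccccc2)CSC[C@@]1(OC(=O)c2ccccc2)C(=O)OC | intermediate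
6 | dimethyl (3R,4R)-3,4-bis(benzoyloxy)thiolane-3,4-dicarboxylate | COC(=O)[C@@]1(OC(=O)c2ccccc2)CSC[C@]1(OC(=O)c2ccccc2)C(=O)OC | intermediate
7 | dimethyl (3R,4R)-3,4-dihydroxythiolane-3,4-dicarboxylate | COC(=O)[C@@]1(O)CSC[C@]1(O)C(=O)OC | intermediate
8 | dimethyl (3R,4R)-3,4-bis[(tert-butyldimethylsilyl)oxy]thiolane-3,4-dicarboxylate | COC(=O)[C@@]1(O[Si](C)(C)C(C)(C)C)CSC[C@]1(O[Si](C)(C)C(C)(C)C)C(=O)OC | intermediate
9 | dimethyl (2R,3R,4R)-3,4-bis[(tert-butyldimethylsilyl)oxy]-2-chlorothiolane-3,4-dicarboxylate (Cl trans to the C3 silyloxy group) | COC(=O)[C@@]1(O[Si](C)(C)C(C)(C)C)[C@@H](Cl)SC[C@]1(O[Si](C)(C)C(C)(C)C)C(=O)OC | intermediate (not isolated)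
10 | dimethyl (2R,3R,4R)-3,4-bis[(tert-butyldimethylsilyl)oxy]-2-chlorothiolane-3,4-dicarboxylate 1,1-dioxide | COC(=O)[C@@]1(O[Si](C)(C)C(C)(C)C)[C@@H](Cl)S(=O)(=O)C[C@]1(O[Si](C)(C)C(C)(C)C)C(=O)OC | intermediate
11 | dimethyl (1S,2R,3R,4R)-2,3-bis[(tert-butyldimethylsilyl)oxy]-5-thiabicyclo[2.1.0]pentane-2,3-dicarboxylate 5,5-dioxide (cis-fused episulfone) | COC(=O)[C@@]1(O[Si](C)(C)C(C)(C)C)[C@@H]2S(=O)(=O)[C@@H]2[C@]1(O[Si](C)(C)C(C)(C)C)C(=O)OC | intermediate (not isolated)
12 | dimethyl (1R,2R)-1,2-bis[(tert-butyldimethylsilyl)oxy]cyclobut-3-ene-1,2-dicarboxylate | COC(=O)[C@@]1(O[Si](C)(C)C(C)(C)C)C=C[C@]1(O[Si](C)(C)C(C)(C)C)C(=O)OC | intermediate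
13 | dimethyl (1R,2R,3R,4R)-3,4-dibromo-1,2-bis[(tert-butyldimethylsilyl)oxy]cyclobutane-1,2-dicarboxylate | COC(=O)[C@@]1(O[Si](C)(C)C(C)(C)C)[C@@H](Br)[C@H](Br)[C@]1(O[Si](C)(C)C(C)(C)C)C(=O)OC | intermediate
14 | dimethyl (1R,2R,3R,4R)-3,4-dibromo-1,2-dihydroxycyclobutane-1,2-dicarboxylate | COC(=O)[C@@]1(O)[C@@H](Br)[C@H](Br)[C@]1(O)C(=O)OC | intermediate
15 | hexanoyl chloride | CCCCCC(Cl)=O | starting material
16 | dimethyl (1R,2R,3R,4R)-3,4-dibromo-1-(hexanoyloxy)-2-hydroxycyclobutane-1,2-dicarboxylate | COC(=O)[C@@]1(OC(=O)CCCCC)[C@@H](Br)[C@H](Br)[C@]1(O)C(=O)OC | intermediate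
17 | Meldrum's acid (2,2-dimethyl-1,3-dioxane-4,6-dione) | CC1(C)OC(=O)CC(=O)O1 | starting material
18 | butanoyl chloride | CCCC(Cl)=O | starting material
19 | 5-(1-hydroxybutylidene)-2,2-dimethyl-1,3-dioxane-4,6-dione | CCCC(O)=C1C(=O)OC(C)(C)OC1=O | intermediate
20 | butanoylketene (3-oxohex-1-en-1-one) | CCCC(=O)C=C=O | intermediate (not isolated)
21 | dimethyl (1R,2R,3R,4R)-3,4-dibromo-1-(hexanoyloxy)-2-[(3-oxohexanoyl)oxy]cyclobutane-1,2-dicarboxylate | COC(=O)[C@@]1(OC(=O)CCCCC)[C@@H](Br)[C@H](Br)[C@]1(OC(=O)CC(=O)CCC)C(=O)OC | intermediate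
22 | methyl (1R,2R,3R,4S)-2,3-dibromo-7-butyl-8-hydroxy-6-oxo-1-[(3-oxohexanoyl)oxy]-5-oxaspiro[3.4]oct-7-ene-1-carboxylate | CCCCC1=C(O)[C@@]2(OC1=O)[C@@H](Br)[C@H](Br)[C@]2(OC(=O)CC(=O)CCC)C(=O)OC | intermediate (not isolated)
23 | (5S,6S,11R,12R)-11,12-dibromo-9-butanoyl-3-butyl-4,10-dihydroxy-1,7-dioxadispiro[4.0.4.2]dodeca-3,9-diene-2,8-dione | CCCCC1=C(O)[C@@]2(OC1=O)[C@@H](Br)[C@H](Br)[C@@]21OC(=O)C(C(=O)CCC)=C1O | intermediate
24 | (5S,6S,11R,12R)-4,10,11,12-tetrabromo-9-butanoyl-3-butyl-1,7-dioxadispiro[4.0.4.2]dodeca-3,9-diene-2,8-dione | CCCCC1=C(Br)[C@@]2(OC1=O)[C@@H](Br)[C@H](Br)[C@@]21OC(=O)C(C(=O)CCC)=C1Br | intermediate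
25 | (5S,6S,11R,12R)-4,10,11,12-tetrabromo-3-butyl-9-[(1R)-1-hydroxybutyl]-1,7-dioxadispiro[4.0.4.2]dodeca-3,9-diene-2,8-dione | CCCCC1=C(Br)[C@@]2(OC1=O)[C@@H](Br)[C@H](Br)[C@@]21OC(=O)C([C@@H](CCC)O)=C1Br | intermediate
26 | (1R)-1-[(5S,6S,11R,12R)-4,10,11,12-tetrabromo-3-butyl-2,8-dioxo-1,7-dioxadispiro[4.0.4.2]dodeca-3,9-dien-9-yl]butyl acetate | CCCCC1=C(Br)[C@@]2(OC1=O)[C@@H](Br)[C@H](Br)[C@@]21OC(=O)C([C@@H](CCC)OC(C)=O)=C1Br | target

**Step count**

Total: 16 steps (15 on the main line and 1 for acyl donor 19). Longest linear sequence: 15 steps (steps 1–10 and 12–16).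

**Steps most likely to fail**

(a) Step 7, the key step. The α-chloro-α-sulfonyl carbanion, which forms first and reversibly, may lose a β-silyloxy group by E1cB elimination (opening towards a 2-sulfolene) faster than the C5 carbanion closes the episulfone. The cyclobutene may also undergo conrotatory ring opening on warming. The fallback changes the nucleofuge and introduces the halogen last. Setting out from 8, oxidation (mCPBA, CH2Cl2) would give the halogen-free sulfone dimethyl (3R,4R)-3,4-bis[(tert-butyldimethylsilyl)oxy]thiolane-3,4-dicarboxylate 1,1-dioxide F1. The halogenative one-flask Ramberg–Bäcklund variant (CBr2F2, KOH on Al2O3, t-BuOH/CH2Cl2, 0 °C) would brominate the sulfonyl carbanion in situ to dimethyl (2R,3R,4R)-2-bromo-3,4-bis[(tert-butyldimethylsilyl)oxy]thiolane-3,4-dicarboxylate 1,1-dioxide F2, which is not isolated. Bromide is expelled in the 1,3-closure much faster than chloride, so episulfone 11 should form before elimination competes. The route is rejoined at 12, which is brominated at once as in step 8.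

(b) Step 8. Site selectivity in the opening of the bromonium ion may be poor or inverted, so that bromide enters on the face flanked by the neighbouring silyloxy group and the other trans-dibromide forms; a slow addition would also give 12 time to ring-open. The fallback replaces kinetic by thermodynamic control. Setting out from 12, the crude bromination mixture containing dimethyl (1R,2R,3S,4S)-3,4-dibromo-1,2-bis[(tert-butyldimethylsilyl)oxy]cyclobutane-1,2-dicarboxylate F3 would be equilibrated by dibromide mutarotation (ZnBr2 cat., 1,2-dichloroethane, 60 °C). Reversible ionisation to a bromonium–bromide ion pair and return at the other carbon interchanges the two trans-dibromides without passing through free 12. The isomer in which each C–Br dipole is anti to the vicinal C–O dipole should be enriched, but the steric terms of the two isomers are nearly balanced, so this preference is not assured. That isomer is separated and the remainder re-equilibrated, coming back to the route at 13.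

(c) Step 14. On the 3-acyltetronic acid of ring B, substitution may occur at the exocyclic acyl carbon instead of C10, or the doubly activated vinylogous acyl bromide may hydrolyse on work-up, which would also remove the substrate of the CBS reduction. The fallback brings the carbinol stereocentre in ready-made, so that neither a 3-acyltetronic acid nor the CBS step is needed.
- Acyl donor: commercial methyl 3-oxohexanoate would be hydrogenated (RuCl2[(R)-BINAP], H2, MeOH) to methyl (3R)-3-hydroxyhexanoate F4. Silylation (TBDPSCl, imidazole) would give methyl (3R)-3-[(tert-butyldiphenylsilyl)oxy]hexanoate F5, saponification (LiOH) would give (3R)-3-[(tert-butyldiphenylsilyl)oxy]hexanoic acid F6, and (COCl)2 with catalytic DMF would give (3R)-3-[(tert-butyldiphenylsilyl)oxy]hexanoyl chloride F7.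
- Setting out from 16, acylation with F7 (pyridine, DMAP) would give dimethyl (1R,2R,3R,4R)-3,4-dibromo-1-(hexanoyloxy)-2-{[(3R)-3-[(tert-butyldiphenylsilyl)oxy]hexanoyl]oxy}cyclobutane-1,2-dicarboxylate F8.
- KN(SiMe3)2 at −78 °C (kept cold so that the β-silyloxy ester enolate does not eliminate) would close both rings through methyl (1R,2R,3R,4S)-2,3-dibromo-7-butyl-8-hydroxy-6-oxo-1-{[(3R)-3-[(tert-butyldiphenylsilyl)oxy]hexanoyl]oxy}-5-oxaspiro[3.4]oct-7-ene-1-carboxylate F9, which is not isolated, to (5S,6S,11R,12R)-11,12-dibromo-3-butyl-9-{(1R)-1-[(tert-butyldiphenylsilyl)oxy]butyl}-4,10-dihydroxy-1,7-dioxadispiro[4.0.4.2]dodeca-3,9-diene-2,8-dione F10.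
- Oxalyl bromide/DMF would give (5S,6S,11R,12R)-4,10,11,12-tetrabromo-3-butyl-9-{(1R)-1-[(tert-butyldiphenylsilyl)oxy]butyl}-1,7-dioxadispiro[4.0.4.2]dodeca-3,9-diene-2,8-dione F11, and HF·pyridine would release alcohol 25, where the route is rejoined before the acetylation.

**Further compounds**

F1 | step 7 | dimethyl (3R,4R)-3,4-bis[(tert-butyldimethylsilyl)oxy]thiolane-3,4-dicarboxylate 1,1-dioxide | COC(=O)[C@@]1(O[Si](C)(C)C(C)(C)C)CS(=O)(=O)C[C@]1(O[Si](C)(C)C(C)(C)C)C(=O)OC
F2 | step 7 | dimethyl (2R,3R,4R)-2-bromo-3,4-bis[(tert-butyldimethylsilyl)oxy]thiolane-3,4-dicarboxylate 1,1-dioxide | COC(=O)[C@@]1(O[Si](C)(C)C(C)(C)C)[C@@H](Br)S(=O)(=O)C[C@]1(O[Si](C)(C)C(C)(C)C)C(=O)OC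
F3 | step 8 | dimethyl (1R,2R,3S,4S)-3,4-dibromo-1,2-bis[(tert-butyldimethylsilyl)oxy]cyclobutane-1,2-dicarboxylate | COC(=O)[C@@]1(O[Si](C)(C)C(C)(C)C)[C@H](Br)[C@@H](Br)[C@]1(O[Si](C)(C)C(C)(C)C)C(=O)OC
F4 | step 14 | methyl (3R)-3-hydroxyhexanoate | CCC[C@@H](O)CC(=O)OC
F5 | step 14 | methyl (3R)-3-[(tert-butyldiphenylsilyl)oxy]hexanoate | CCC[C@@H](O[Si](c1ccccc1)(c1ccccc1)C(C)(C)C)CC(=O)OC
F6 | step 14 | (3R)-3-[(tert-butyldiphenylsilyl)oxy]hexanoic acid | CCC[C@@H](O[Si](c1ccccc1)(c1ccccc1)C(C)(C)C)CC(=O)O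
F7 | step 14 | (3R)-3-[(tert-butyldiphenylsilyl)oxy]hexanoyl chloride | CCC[C@@H](O[Si](c1ccccc1)(c1ccccc1)C(C)(C)C)CC(Cl)=O
F8 | step 14 | dimethyl (1R,2R,3R,4R)-3,4-dibromo-1-(hexanoyloxy)-2-{[(3R)-3-[(tert-butyldiphenylsilyl)oxy]hexanoyl]oxy}cyclobutane-1,2-dicarboxylate | COC(=O)[C@@]1(OC(=O)CCCCC)[C@@H](Br)[C@H](Br)[C@]1(OC(=O)C[C@@H](CCC)O[Si](c1ccccc1)(c1ccccc1)C(C)(C)C)C(=O)OC
F9 | step 14 | methyl (1R,2R,3R,4S)-2,3-dibromo-7-butyl-8-hydroxy-6-oxo-1-{[(3R)-3-[(tert-butyldiphenylsilyl)oxy]hexanoyl]oxy}-5-oxaspiro[3.4]oct-7-ene-1-carboxylate | CCCCC1=C(O)[C@@]2(OC1=O)[C@@H](Br)[C@H](Br)[C@]2(OC(=O)C[C@@H](CCC)O[Si](c1ccccc1)(c1ccccc1)C(C)(C)C)C(=O)OC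
F10 | step 14 | (5S,6S,11R,12R)-11,12-dibromo-3-butyl-9-{(1R)-1-[(tert-butyldiphenylsilyl)oxy]butyl}-4,10-dihydroxy-1,7-dioxadispiro[4.0.4.2]dodeca-3,9-diene-2,8-dione | CCCCC1=C(O)[C@@]2(OC1=O)[C@@H](Br)[C@H](Br)[C@@]21OC(=O)C([C@@H](CCC)O[Si](c3ccccc3)(c3ccccc3)C(C)(C)C)=C1O
F11 | step 14 | (5S,6S,11R,12R)-4,10,11,12-tetrabromo-3-butyl-9-{(1R)-1-[(tert-butyldiphenylsilyl)oxy]butyl}-1,7-dioxadispiro[4.0.4.2]dodeca-3,9-diene-2,8-dione | CCCCC1=C(Br)[C@@]2(OC1=O)[C@@H](Br)[C@H](Br)[C@@]21OC(=O)C([C@@H](CCC)O[Si](c3ccccc3)(c3ccccc3)C(C)(C)C)=C1Br
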